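**Retrosynthetic overview**
1. Target 14 ⇒ umbelliferone 13 + epoxy alcohol 12 (aryl ether made last); 12 ⇒ Z-allylic alcohol 11 by reagent-controlled epoxidation.
2. 11 ⇒ dihydropyranone acid 8 by a lactone ring switch: hydride opening of the six-membered unsaturated lactone frees the Z-allylic alcohol and the secondary hydroxyl, which recloses on the α-hydroxy acid to give the five-membered lactone.
3. 8 ⇒ 2-pyranone 6 by enantioselective hydrogenation of the 5,6-double bond (sets the secondary carbinol; the ring fixes the Z-alkene).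
4. 6 ⇒ 4,6-dimethyl-2-pyranone 1 + tert-butyl pyruvate 4 by a catalytic enantioselective vinylogous Mukaiyama aldol (the whole C10 chain in one C–C bond; sets the tertiary carbinol).
5. Ring order: pyranone (bought) → γ-lactone (step 5) → epoxide (step 6); the coumarin is bought and joined last.

The MeO-BIPHEP antipode used is the one whose ruthenium catalyst adds hydrogen to the face of 6 that gives the (2R)-dihydropyranyl centre of 7.

**Step 1**
Reactants: 1 4,6-dimethyl-2H-pyran-2-one
Product: 3 trimethyl[(4-methyl-6-methylidene-6H-pyran-2-yl)oxy]silane, via lithium trienolate 2 (not isolated)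
Conditions: LiN(i-Pr)2 (1.05 equiv), THF, −78 °C; Me3SiCl (1.2 equiv), −78 → 0 °C; pentane, filtration under argon, used crude
Reagents that add atoms: chlorotrimethylsilane C[Si](C)(C)Cl; lithium diisopropylamide [Li+].CC(C)[N-]C(C)C (supplies the lithium of 2)
Why: Kinetic deprotonation of the 6-methyl group gives the linearly conjugated trienolate (the 4-methyl anion is only cross-conjugated), and O-silylation of this extended lactone enolate gives the silyl trienol ether as in the making of 2-silyloxyfurans (vinylogous enolate silylation); no stereocentre is formed.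

**Step 2**
Reactants: 3 trimethyl[(4-methyl-6-methylidene-6H-pyran-2-yl)oxy]silane; 4 tert-butyl 2-oxopropanoate (tert-butyl pyruvate)
Product: 6 tert-butyl (2S)-2-hydroxy-2-methyl-3-(4-methyl-2-oxo-2H-pyran-6-yl)propanoate, via silyl ether 5 (not isolated)
Conditions: Cu(OTf)2 (10 mol%), (S,S)-t-Bu-box [2,2'-(propane-2,2-diyl)bis((4S)-4-tert-butyl-4,5-dihydrooxazole)] (11 mol%), THF, −78 °C; then 1 M HCl, THF, 0 °C
Reagents that add atoms: none
Why: Proposed new method: the pyruvate chelates the copper–bis(oxazoline) Lewis acid through both carbonyl oxygens, the ligand tert-butyl groups block the re face of the ketone, and the trienol ether attacks the si face through its exocyclic CH2 (attack there restores the pyranone) to give the (S)-tertiary carbinol; the closest known reactions are the copper–bis(oxazoline)-catalysed Mukaiyama aldol additions of enolsilanes, silylketene acetals and 2-(trimethylsilyloxy)furan to pyruvate esters.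

**Step 3**
Reactants: 6 tert-butyl (2S)-2-hydroxy-2-methyl-3-(4-methyl-2-oxo-2H-pyran-6-yl)propanoate
Product: 7 tert-butyl (2S)-2-hydroxy-2-methyl-3-[(2R)-4-methyl-6-oxo-3,6-dihydro-2H-pyran-2-yl]propanoate
Conditions: Ru(OAc)2[MeO-BIPHEP] (1 mol%; ligand = (6,6'-dimethoxybiphenyl-2,2'-diyl)bis(diphenylphosphine), antipode chosen to give the (2R) ring centre), HBF4·OEt2 (2 mol%), H2 (60 bar), i-PrOH/CH2Cl2, 60 °C, stopped after 1 equiv H2
Reagents that add atoms: none
Why: Enantioselective hydrogenation of 2-pyranones with cationic ruthenium–atropisomeric diphosphine catalysts reduces the enol-ester 5,6-double bond and leaves the conjugated 3,4-double bond, so the secondary carbinol carbon is set by catalyst control while the ring holds the trisubstituted alkene in the Z geometry.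

**Step 4**
Reactants: 7 tert-butyl (2S)-2-hydroxy-2-methyl-3-[(2R)-4-methyl-6-oxo-3,6-dihydro-2H-pyran-2-yl]propanoate
Product: 8 (2S)-2-hydroxy-2-methyl-3-[(2R)-4-methyl-6-oxo-3,6-dihydro-2H-pyran-2-yl]propanoic acid
Conditions: CF3CO2H/CH2Cl2 (1:4), 0 °C → rt
Reagents that add atoms: none
Why: Acidolysis of the tert-butyl ester (loss of 2-methylpropene) frees the acid without touching the conjugated lactone, the tertiary alcohol or either stereocentre.

**Step 5**
Reactants: 8 (2S)-2-hydroxy-2-methyl-3-[(2R)-4-methyl-6-oxo-3,6-dihydro-2H-pyran-2-yl]propanoic acid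
Product: 11 (3S,5R)-3-hydroxy-5-[(2Z)-4-hydroxy-2-methylbut-2-en-1-yl]-3-methyloxolan-2-one, via lactol acid 9 (not isolated), via trihydroxy acid 10 (not isolated)
Conditions: i-Bu2AlH (3.3 equiv), THF/CH2Cl2, −78 °C; MeOH; then NaBH4, CeCl3·7H2O, MeOH, 0 °C; then 1 M HCl to pH 3, EtOAc, 0 °C → rt
Reagents that add atoms: none
Why: i-Bu2AlH first turns CO2H and OH into an aluminium carboxylate and alkoxide that are inert at −78 °C and then reduces the lactone to the lactol, Luche reduction of the ring-opened Z-enal gives the allylic alcohol, and on acidification the freed secondary hydroxyl closes on the acid to the five-membered lactone (translactonisation), with no bond to either stereocentre broken.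

**Step 6**
Reactants: 11 (3S,5R)-3-hydroxy-5-[(2Z)-4-hydroxy-2-methylbut-2-en-1-yl]-3-methyloxolan-2-one
Product: 12 (3S,5S)-3-hydroxy-5-{[(2R,3S)-3-(hydroxymethyl)-2-methyloxiran-2-yl]methyl}-3-methyloxolan-2-one
Conditions: Ti(Oi-Pr)4 (1.0 equiv), L-(+)-diethyl tartrate (1.2 equiv), t-BuOOH (2 equiv, decane), 4 Å MS, CH2Cl2, −20 °C
Reagents that add atoms: tert-butyl hydroperoxide CC(C)(C)OO
Why: Sharpless asymmetric epoxidation with L-(+)-tartrate delivers oxygen to the face of the Z-allylic alcohol that gives the (2S,3R)-type epoxy alcohol (as nerol gives (2S,3R)-epoxynerol), a reagent-controlled step that sets both epoxide centres and leaves the minor isomer as a separable diastereomer.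

**Step 7**
Reactants: 12 (3S,5S)-3-hydroxy-5-{[(2R,3S)-3-(hydroxymethyl)-2-methyloxiran-2-yl]methyl}-3-methyloxolan-2-one; 13 7-hydroxy-2H-chromen-2-one (umbelliferone)
Product: 14 7-{[(2S,3R)-3-{[(2S,4S)-4-hydroxy-4-methyl-5-oxooxolan-2-yl]methyl}-3-methyloxiran-2-yl]methoxy}-2H-chromen-2-one
Conditions: PPh3, DIAD, THF, 0 °C → rt
Reagents that add atoms: none
Why: Mitsunobu etherification, in which the acidic coumarin phenol (pKa about 8) displaces the primary oxyphosphonium at CH2, so the epoxide centres are untouched and the tertiary alcohol does not react.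

**Compound list**
1 | 4,6-dimethyl-2H-pyran-2-one | CC1=CC(=O)OC(C)=C1 | starting material
2 | lithium 4-methyl-6-methylidene-6H-pyran-2-olate | [Li+].[O-]C1=CC(C)=CC(=C)O1 | intermediate
3 | trimethyl[(4-methyl-6-methylidene-6H-pyran-2-yl)oxy]silane | C=C1C=C(C)C=C(O[Si](C)(C)C)O1 | intermediate
4 | tert-butyl 2-oxopropanoate | CC(=O)C(=O)OC(C)(C)C | starting material
5 | tert-butyl (2S)-2-methyl-3-(4-methyl-2-oxo-2H-pyran-6-yl)-2-[(trimethylsilyl)oxy]propanoate | C[C@](O[Si](C)(C)C)(CC1=CC(C)=CC(=O)O1)C(=O)OC(C)(C)C | intermediate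
6 | tert-butyl (2S)-2-hydroxy-2-methyl-3-(4-methyl-2-oxo-2H-pyran-6-yl)propanoate | C[C@](O)(CC1=CC(C)=CC(=O)O1)C(=O)OC(C)(C)C | intermediate
7 | tert-butyl (2S)-2-hydroxy-2-methyl-3-[(2R)-4-methyl-6-oxo-3,6-dihydro-2H-pyran-2-yl]propanoate | C[C@](O)(C[C@H]1CC(C)=CC(=O)O1)C(=O)OC(C)(C)C | intermediate
8 | (2S)-2-hydroxy-2-methyl-3-[(2R)-4-methyl-6-oxo-3,6-dihydro-2H-pyran-2-yl]propanoic acid | C[C@](O)(C[C@H]1CC(C)=CC(=O)O1)C(=O)O | intermediate
9 | (2S)-2-hydroxy-3-[(2R)-6-hydroxy-4-methyl-3,6-dihydro-2H-pyran-2-yl]-2-methylpropanoic acid (lactol, both anomers) | C[C@](O)(C[C@H]1CC(C)=CC(O)O1)C(=O)O | intermediate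
10 | (2S,4R,6Z)-2,4,8-trihydroxy-2,6-dimethyloct-6-enoic acid | C[C@](O)(C[C@H](O)C/C(C)=C\CO)C(=O)O | intermediate
11 | (3S,5R)-3-hydroxy-5-[(2Z)-4-hydroxy-2-methylbut-2-en-1-yl]-3-methyloxolan-2-one | C[C@]1(O)C[C@@H](C/C(C)=C\CO)OC1=O | intermediate
12 | (3S,5S)-3-hydroxy-5-{[(2R,3S)-3-(hydroxymethyl)-2-methyloxiran-2-yl]methyl}-3-methyloxolan-2-one (C-5 goes from R to S by priority change only, same geometry) | C[C@]1(O)C[C@@H](C[C@@]2(C)O[C@H]2CO)OC1=O | intermediate
13 | 7-hydroxy-2H-chromen-2-one (umbelliferone) | Oc1ccc2ccc(=O)oc2c1 | starting material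
14 | 7-{[(2S,3R)-3-{[(2S,4S)-4-hydroxy-4-methyl-5-oxooxolan-2-yl]methyl}-3-methyloxiran-2-yl]methoxy}-2H-chromen-2-one (CNP0246010.1) | C[C@]1(O)C[C@@H](C[C@@]2(C)O[C@H]2COc2ccc3ccc(=O)oc3c2)OC1=O | target

**Step count and risks**
Total step count: 7. Longest linear sequence: 7 steps (from 1; 4 and 13 are bought).

The three steps most likely to fail:

Step 2 (new reaction; it also rests on clean O-silylation and on 6-methyl selectivity in step 1). The fallback sets out from 2. The lithium trienolate 2 is added without silylation to 4 (THF, −78 °C, uncatalysed aldol addition) and gives the racemic carbinol tert-butyl 2-hydroxy-2-methyl-3-(4-methyl-2-oxo-2H-pyran-6-yl)propanoate F1. F1 is hydrogenated as in step 3, where the catalyst fixes the ring carbon in both enantiomers. This gives 7 beside its side-chain epimer tert-butyl (2R)-2-hydroxy-2-methyl-3-[(2R)-4-methyl-6-oxo-3,6-dihydro-2H-pyran-2-yl]propanoate F2, and the two diastereomers are parted by chromatography. The route is rejoined at 7; the tertiary carbinol is then secured by separation, not by catalysis, and at most half of the material is used.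

Step 3 (chemoselectivity and level of induction on a new, branched pyranone). The fallback sets out from 4 and builds the dihydropyranone by aldol chemistry instead of hydrogenation.
- S-ethyl ethanethioate with LiN(i-Pr)2 and Me3SiCl gives [(1-(ethylsulfanyl)ethenyl)oxy]trimethylsilane F3.
- The known Cu(OTf)2/(S,S)-t-Bu-box Mukaiyama aldol of F3 with 4 gives the silyl ether tert-butyl (2S)-4-(ethylsulfanyl)-2-methyl-4-oxo-2-[(trimethylsilyl)oxy]butanoate F4, and dilute acid gives the carbinol tert-butyl (2S)-4-(ethylsulfanyl)-2-hydroxy-2-methyl-4-oxobutanoate F5.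
- Fukuyama reduction (Et3SiH, Pd/C, acetone) gives the aldehyde tert-butyl (2S)-2-hydroxy-2-methyl-4-oxobutanoate F6.
- A vinylogous Mukaiyama aldol of F6 with [(1-ethoxy-3-methylbuta-1,3-dien-1-yl)oxy]trimethylsilane F7 (from ethyl 3-methylbut-2-enoate, LiN(i-Pr)2, Me3SiCl) is run under CuF2/Tol-BINAP/fluoride catalysis. The copper aldolate of the cis-enoate lactonises in the flask to the dihydropyranone.
- The secondary carbinol is set by 1,3-anti induction from the β-oxygenated aldehyde, reinforced by the matched Tol-BINAP enantiomer. The route is rejoined at 7.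

Step 5 (reduction of the lactone beside a free α-hydroxy acid, and the ring switch). The fallback sets out from 7 and leaves out step 4. i-Bu2AlH at −78 °C reduces only the lactone, because the tert-butyl ester next to the quaternary carbon is inert, and gives the lactol ester tert-butyl (2S)-2-hydroxy-3-[(2R)-6-hydroxy-4-methyl-3,6-dihydro-2H-pyran-2-yl]-2-methylpropanoate F8. NaBH4/CeCl3·7H2O in MeOH gives the diol ester tert-butyl (2S,4R,6Z)-2,4,8-trihydroxy-2,6-dimethyloct-6-enoate F9. NaH in THF (0 °C → rt) then closes the secondary alkoxide on the tert-butyl ester (base-mediated translactonisation, no acid near the allylic alcohol). The route is rejoined at 11.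

**Further compounds**
F1 | step 2 | tert-butyl 2-hydroxy-2-methyl-3-(4-methyl-2-oxo-2H-pyran-6-yl)propanoate (racemic) | CC(O)(CC1=CC(C)=CC(=O)O1)C(=O)OC(C)(C)C
F2 | step 2 | tert-butyl (2R)-2-hydroxy-2-methyl-3-[(2R)-4-methyl-6-oxo-3,6-dihydro-2H-pyran-2-yl]propanoate | C[C@@](O)(C[C@H]1CC(C)=CC(=O)O1)C(=O)OC(C)(C)C
F3 | step 3 | [(1-(ethylsulfanyl)ethenyl)oxy]trimethylsilane | CCSC(=C)O[Si](C)(C)C
F4 | step 3 | tert-butyl (2S)-4-(ethylsulfanyl)-2-methyl-4-oxo-2-[(trimethylsilyl)oxy]butanoate | CCSC(=O)C[C@](C)(O[Si](C)(C)C)C(=O)OC(C)(C)C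
F5 | step 3 | tert-butyl (2S)-4-(ethylsulfanyl)-2-hydroxy-2-methyl-4-oxobutanoate | CCSC(=O)C[C@](C)(O)C(=O)OC(C)(C)C
F6 | step 3 | tert-butyl (2S)-2-hydroxy-2-methyl-4-oxobutanoate | O=CC[C@](C)(O)C(=O)OC(C)(C)C
F7 | step 3 | [(1-ethoxy-3-methylbuta-1,3-dien-1-yl)oxy]trimethylsilane | CCOC(=CC(C)=C)O[Si](C)(C)C
F8 | step 5 | tert-butyl (2S)-2-hydroxy-3-[(2R)-6-hydroxy-4-methyl-3,6-dihydro-2H-pyran-2-yl]-2-methylpropanoate | C[C@](O)(C[C@H]1CC(C)=CC(O)O1)C(=O)OC(C)(C)C
F9 | step 5 | tert-butyl (2S,4R,6Z)-2,4,8-trihydroxy-2,6-dimethyloct-6-enoate | C[C@](O)(C[C@H](O)C/C(C)=C\CO)C(=O)OC(C)(C)C
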